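Pick the recipe by its rate. You have two recipes for a 10 h run, Wednesday's and Thursday's, and the earlier runs to judge them by.

| flask | starting material | reagent | protic impurity | free catalyst | added ligand | remark | time |
|---|---|---|---|---|---|---|---|
| dusk | 0.24 M | 0.36 M | 0.20 M | 40 mM | 110 mM | run made earlier |  |
| winter | 0.48 M | 0.36 M | 0.20 M | 40 mM | 110 mM | run made earlier |  |
| spring | 0.40 M | 0.22 M | 0.20 M | 40 mM | 110 mM | run made earlier |  |
| Wednesday's | 0.60 M | 0.100 M | 0.200 M | 20 mM | 110 mM |  | 10 h |
| Thursday's | 0.40 M | 0.360 M | 0.200 M | 40 mM | 110 mM |  | 10 h |

- dusk (time / h: target / %): 0.333: 0; 1.00: 0.6; 2.00: 3.6; 2.50: 5.1; 4.00: 9.4; 5.00: 12.6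
- winter (time / h: target / %): 0.333: 0; 1.00: 0.4; 2.00: 1.7; 2.50: 2.6; 4.00: 6.2; 5.00: 8.4
- spring (time / h: target / %): 0.417: 0; 1.33: 2.0; 2.50: 3.3; 4.00: 6.2; 5.00: 7.2

(readings scatter by 0.5 percentage points)

- a reading or a percentage of target counts all its forms, free or not
- no earlier run changes the charge of free catalyst; that part of a forecast is a guess

* which of the two ends with the higher amount of target, in percent of the starting material charged ("neither" if they lie within 2 percentage points) (Wednesday's / Thursday's / neither)
* target at the end, in percent of the starting material charged, Wednesday's
* target at the end, in percent of the starting material charged, Thursday's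

In the dusk and winter readings the target appears after a lag (an induction period) and then climbs nearly straight. So take the slope from the 2.00 h reading to the last one and turn it into molar terms. That slope is the straight-line rate. The dusk run reads 0.00720 M/h and the winter run 0.0107 M/h. Running those two lines back to zero gives a mean lag of 1.02 h. These are readings, so they carry the scatter.

Thursday's charge of starting material lies between those two runs, with the same reagent and free catalyst. Interpolating gives my estimate of its straight-line rate, r = 0.00955 M/h. My reckoning for Thursday's is r times the time after the lag, divided by the charge, which is 21.4 %.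

For Wednesday's, look at the spring run first. Its rate of 0.00624 M/h is 0.653 of r, while its reagent is 0.611 of Thursday's, so I scale the rate with reagent. Scaling with free catalyst as well is a guess, and I leave the starting material out. That gives 0.00133 M/h, or 1.98 % of Wednesday's larger charge. I would charge Thursday's, since its reckoned yield is higher.

The forecast also names Thursday's: 2.5 % (1 % to 5 %) for Wednesday's and 19.5 % (15.5 % to 23 %) for Thursday's. Its Thursday figure sits below mine, as it reckons “with mild slowing from reagent use”.

The flasks end at 19.4 % for Thursday's and 5.58 % for Wednesday's.

    catalyst intermediate C ⇌ catalyst intermediate D (K = 1.40, k = 3.00 /h)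
    starting material + free catalyst → catalyst intermediate A (k = 6.50 /M/h)
    reagent + catalyst intermediate B → catalyst intermediate C (k = 8.00 /M/h)
    catalyst intermediate A → catalyst intermediate B (k = 3.30 /h)
    catalyst intermediate D → free catalyst + target (k = 0.820 /h)
    free catalyst + added ligand ⇌ idle complex A (K = 9.20 /M, k = 8.10 /M/h)
    starting material + protic impurity → quenched substrate (k = 1.10 /M/h)
    free catalyst + target ⇌ idle complex B, settled at all times (K = 2.20 /M)

Thursday's ends higher, as chosen, and Wednesday's ends above my 1.98 %. At the end, Thursday's holds 44.6 % of its starting material as quenched substrate, more than it holds as target. Thursday's mean rate after the lag is 0.00866 M/h, below r. For Thursday's flask read at 6.0 h, r gives 11.9 %, and that flask holds 11.5 % of target.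

(All runs come from a simulation from invented constants, noise included.)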